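**Plan**
- Retrosynthetic cuts, in order: C4–C4a (aryl ketone, from an aryl bromide and an ester), C3–C1' (tertiary carbinol to ring B, aldol), O1–C2 (phenol alkylation), then the two aryl–CH2 bonds at C6 and C8 and the two prenyl C=C bonds (cross-coupling, cross-metathesis).
- Enabling feature: ring B (C1'–C6') is a resorcinol with oxygen on C2' and C4', bonded through C1' to the tertiary carbinol C3. It is therefore the dehydrogenated form of a 3-alkoxycyclohex-2-enone (C2' = carbonyl carbon, C4' = alkoxy carbon, C1' = α'-carbon), and C3, lying between C2–O1 and C4, is the ketone carbon of a 3-aryloxypyruvate ester.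
- Forward order: ring A is present from the start (4-bromoresorcinol) and is silylated, iodinated, allylated, turned into the diprenyl compound and O-alkylated. The carbocycle from cyclohexane-1,3-dione is joined at C3–C1' and then aromatized to ring B. Ring C closes last at C4–C4a.
- Stereochemistry: the only stereocentre, C3 (R), is set in the aldol step by a chiral copper bis(oxazoline) catalyst and is quaternary from then on. The C1' centre formed with it disappears on aromatization.

Key step: step 8

Assumption: the SMILES is read as the (3R)-enantiomer; chroman-4-one numbering is used (O1, C2, C3, C4, C4a, C5–C8, C8a; ring B C1'–C6'), with ring A the benzo ring, ring B the pendant aryl ring and ring C the pyranone ring.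

**Step 1**
Reactants: 1 4-bromoresorcinol
Product: 2 2-bromo-5-(triisopropylsilyloxy)phenol
Conditions: TIPSCl (1.05 equiv), imidazole, DMF, 0 °C
Reagents that add atoms: triisopropylsilyl chloride, CC(C)[Si](Cl)(C(C)C)C(C)C
Why: Silyl ether formation under steric control: the hydroxyl para to bromine is unhindered, whereas the one ortho to bromine is shielded and hydrogen-bonded to the halogen, so the bulky silyl chloride should react at the former only.

**Step 2**
Reactants: 2 2-bromo-5-(triisopropylsilyloxy)phenol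
Product: 3 6-bromo-2,4-diiodo-3-(triisopropylsilyloxy)phenol
Conditions: NIS (2.2 equiv), TsOH (cat.), MeCN, 0 °C → rt
Reagents that add atoms: N-iodosuccinimide, O=C1CCC(=O)N1I
Why: Electrophilic aromatic iodination directed by the free hydroxyl to its open ortho and para carbons, which are the two carbons flanking the silyloxy group; the remaining ring hydrogen is meta to both oxygens and the other ortho carbon is blocked by bromine.

**Step 3**
Reactants: 3 6-bromo-2,4-diiodo-3-(triisopropylsilyloxy)phenol; 4 allyltributylstannane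
Product: 5 2,4-diallyl-6-bromo-3-(triisopropylsilyloxy)phenol
Conditions: Pd(PPh3)4 (5 mol%), CuI (10 mol%), DMF, 70 °C
Reagents that add atoms: none
Why: Twofold Stille coupling: zerovalent palladium inserts into the two C–I bonds much faster than into the electron-rich C–Br bond, allyl is transferred from tin, and the neutral, fluoride-free conditions leave the aryl silyl ether and the free phenol untouched.

**Step 4**
Reactants: 5 2,4-diallyl-6-bromo-3-(triisopropylsilyloxy)phenol; 6 2-methyl-2-butene
Product: 7 6-bromo-2,4-bis(3-methylbut-2-en-1-yl)-3-(triisopropylsilyloxy)phenol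
Conditions: second-generation Grubbs catalyst RuCl2(=CHPh)(PCy3)(H2IMes) (5 mol%), 2-methyl-2-butene (excess)/CH2Cl2, 40 °C, sealed tube
Reagents that add atoms: none
Why: Olefin cross-metathesis of each terminal allyl group with an excess of the trisubstituted alkene exchanges CH2 for C(CH3)2 and releases propene, and the ruthenium carbene tolerates the phenol, the aryl bromide and the silyl ether.

**Step 5**
Reactants: 7 6-bromo-2,4-bis(3-methylbut-2-en-1-yl)-3-(triisopropylsilyloxy)phenol; 8 ethyl bromopyruvate
Product: 9 ethyl 3-[2-bromo-4,6-bis(3-methylbut-2-en-1-yl)-5-(triisopropylsilyloxy)phenoxy]-2-oxopropanoate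
Conditions: K2CO3, acetone, 0 °C → rt
Reagents that add atoms: none
Why: Williamson ether synthesis at the only free hydroxyl with an α-bromo ketone, an SN2 electrophile reactive enough for a phenoxide with two ortho substituents, under a weak base at low temperature so that the enolisable keto ester is not condensed further.

**Step 6**
Reactants: 10 cyclohexane-1,3-dione
Product: 11 3-(allyloxy)cyclohex-2-en-1-one
Conditions: allyl alcohol, TsOH (cat.), benzene, reflux, Dean–Stark trap
Reagents that add atoms: allyl alcohol, C=CCO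
Why: Acid-catalysed vinylogous esterification of the enolised 1,3-dione with the alcohol, driven by azeotropic removal of water.

**Step 7**
Reactants: 11 3-(allyloxy)cyclohex-2-en-1-one
Product: 13 1-(allyloxy)-3-(trimethylsilyloxy)cyclohexa-1,3-diene, via lithium dienolate 12 (not isolated)
Conditions: LiN(i-Pr)2, THF, −78 °C; TMSCl, −78 → 0 °C; non-aqueous work-up, used without heating
Reagents that add atoms: chlorotrimethylsilane, C[Si](C)(C)Cl
Why: Kinetic α'-deprotonation of the vinylogous ester and O-silylation of the cross-conjugated enolate (silyl enol ether formation) give the 1-alkoxy-3-silyloxy diene, which is kept cold because as an allyl vinyl ether it could undergo Claisen rearrangement.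

**Step 8**
Reactants: 9 ethyl 3-aryloxypyruvate of ring A; 13 1-(allyloxy)-3-(trimethylsilyloxy)cyclohexa-1,3-diene
Product: 15 ethyl (2R)-2-[4-(allyloxy)-2-oxocyclohex-3-en-1-yl]-3-[2-bromo-4,6-bis(3-methylbut-2-en-1-yl)-5-(triisopropylsilyloxy)phenoxy]-2-hydroxypropanoate (both epimers at the cyclohexenone C1), via trimethylsilyl ether 14 (not isolated)
Conditions: Cu(OTf)2 (10 mol%), 2,2'-isopropylidenebis[(4S)-4-tert-butyl-2-oxazoline] (11 mol%), THF, −78 °C; then 10% aq. citric acid, THF, 0 °C
Reagents that add atoms: none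
Why: Mukaiyama aldol addition: keto ester 9 chelates the copper centre through its ketone and ester carbonyl oxygens, the silyl dienol ether 13 attacks the activated ketone carbon through the CH carbon of its silyl enol ether (the future C1') in an open transition state, and transfer of the trimethylsilyl group to the copper-bound alkoxide gives 14 and releases the catalyst. The closest known reaction type is the divalent-copper bis(oxazoline)-catalysed addition of enolsilanes and of 1-alkoxy-3-silyloxy dienes to pyruvate esters. No ring is closed, only the C3–C1' bond forms, and a hetero-Diels–Alder adduct, if it arose, would be a bridged ketal that the acidic work-up opens to the same hydroxy enone. The C3 configuration is controlled by the ligand: in the square-planar chelate the tert-butyl group of the (S,S)-ligand covers the re face of the ketone, so attack on the si face should give the (2R)-alcohol, which corresponds to (3R) in the target. The centre at C1' of the cyclohexenone is under no control and needs none, because it is removed by the aromatization in step 9. The step needs chemoselectivity for the ketone over the ester and for the diene over the prenyl and allyl alkenes, secured by chelate activation of the 1,2-dicarbonyl unit and by the far higher π-nucleophilicity of the doubly oxygen-substituted diene, and it needs two-point binding that the ether oxygen does not disturb, which the two ortho substituents of ring A help to ensure by shielding that oxygen.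

**Step 9**
Reactants: 15 aldol adduct
Product: 17 ethyl (2R)-2-[4-(allyloxy)-2-(triethylsilyloxy)phenyl]-3-[2-bromo-4,6-bis(3-methylbut-2-en-1-yl)-5-(triisopropylsilyloxy)phenoxy]-2-(triethylsilyloxy)propanoate, via bis(triethylsilyl) dienol ether 16 (not isolated)
Conditions: TESOTf (3.5 equiv), Et3N (5 equiv), CH2Cl2, −78 → 0 °C; evaporation, pentane filtration; DDQ (1.1 equiv), 2,4,6-collidine, benzene, 0 °C → rt
Reagents that add atoms: triethylsilyl trifluoromethanesulfonate, CC[Si](CC)(CC)OS(=O)(=O)C(F)(F)F
Why: Silyl triflate and amine cap the tertiary alcohol and turn the vinylogous ester into a silyloxy diene (soft enolisation), and DDQ then abstracts hydride from a ring CH2 of this electron-rich diene so that proton loss gives the aryl silyl ether (dehydrogenative aromatization); either regioisomer of the dienol ether leads to the same arene, and C3, already silylated and without a hydrogen, cannot be scrambled by retro-aldol cleavage.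

**Step 10**
Reactants: 17 bis(triethylsilyl) aryl bromide ester
Product: 19 (3R)-3-[4-(allyloxy)-2-(triethylsilyloxy)phenyl]-6,8-bis(3-methylbut-2-en-1-yl)-3-(triethylsilyloxy)-7-(triisopropylsilyloxy)chroman-4-one, via aryllithium 18 (not isolated)
Conditions: t-BuLi (2.1 equiv), THF, −78 → −40 °C; aq. NH4Cl
Reagents that add atoms: none
Why: Parham cyclization: bromine–lithium exchange at −78 °C is faster than any attack of t-BuLi on the hindered ester, and the aryllithium then acylates itself on the ester in a 6-exo-trig closure (C4–C4a) with loss of ethoxide, C3 being quaternary and untouched.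

**Step 11**
Reactants: 19 protected chromanone
Product: 20 (3R)-3-[4-(allyloxy)-2-hydroxyphenyl]-3,7-dihydroxy-6,8-bis(3-methylbut-2-en-1-yl)chroman-4-one
Conditions: Bu4NF, AcOH (1:1, 4 equiv), THF, 0 °C → rt
Reagents that add atoms: none
Why: Fluoride-induced desilylation removes the two aryl silyl ethers and the tertiary triethylsilyl ether, and acetic acid buffering keeps phenoxide and alkoxide from accumulating so that the tertiary α-hydroxy ketone is not exposed to base.

**Step 12**
Reactants: 20 4'-O-allyl ether of the target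
Product: 21 (3R)-3-(2,4-dihydroxyphenyl)-3,7-dihydroxy-6,8-bis(3-methylbut-2-en-1-yl)chroman-4-one
Conditions: Pd(PPh3)4 (5 mol%), morpholine, THF, rt
Reagents that add atoms: none
Why: Tsuji–Trost deallylation: zerovalent palladium ionises the aryl allyl ether to a π-allyl complex that morpholine traps, while the C-bound prenyl groups carry no leaving group and the aryl bromide that would have competed for palladium is no longer present.

**Compound list**
1 | 4-bromoresorcinol | Oc1ccc(Br)c(O)c1 | starting material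
2 | 2-bromo-5-(triisopropylsilyloxy)phenol | Oc1cc(O[Si](C(C)C)(C(C)C)C(C)C)ccc1Br | intermediate
3 | 6-bromo-2,4-diiodo-3-(triisopropylsilyloxy)phenol | Oc1c(I)c(O[Si](C(C)C)(C(C)C)C(C)C)c(I)cc1Br | intermediate
4 | allyltributylstannane | C=CC[Sn](CCCC)(CCCC)CCCC | starting material
5 | 2,4-diallyl-6-bromo-3-(triisopropylsilyloxy)phenol | Oc1c(CC=C)c(O[Si](C(C)C)(C(C)C)C(C)C)c(CC=C)cc1Br | intermediate
6 | 2-methyl-2-butene | CC=C(C)C | starting material
7 | 6-bromo-2,4-bis(3-methylbut-2-en-1-yl)-3-(triisopropylsilyloxy)phenol | Oc1c(CC=C(C)C)c(O[Si](C(C)C)(C(C)C)C(C)C)c(CC=C(C)C)cc1Br | intermediate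
8 | ethyl bromopyruvate | CCOC(=O)C(=O)CBr | starting material
9 | ethyl 3-[2-bromo-4,6-bis(3-methylbut-2-en-1-yl)-5-(triisopropylsilyloxy)phenoxy]-2-oxopropanoate | CCOC(=O)C(=O)COc1c(Br)cc(CC=C(C)C)c(O[Si](C(C)C)(C(C)C)C(C)C)c1CC=C(C)C | intermediate
10 | cyclohexane-1,3-dione | O=C1CCCC(=O)C1 | starting material
11 | 3-(allyloxy)cyclohex-2-en-1-one | C=CCOC1=CC(=O)CCC1 | intermediate
12 | lithium 5-(allyloxy)cyclohexa-1,5-dien-1-olate (not isolated) | [Li]OC1=CCCC(OCC=C)=C1 | intermediate
13 | 1-(allyloxy)-3-(trimethylsilyloxy)cyclohexa-1,3-diene | C=CCOC1=CC(O[Si](C)(C)C)=CCC1 | intermediate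
14 | ethyl (2R)-2-[4-(allyloxy)-2-oxocyclohex-3-en-1-yl]-3-[2-bromo-4,6-bis(3-methylbut-2-en-1-yl)-5-(triisopropylsilyloxy)phenoxy]-2-(trimethylsilyloxy)propanoate (not isolated) | CCOC(=O)[C@](O[Si](C)(C)C)(COc1c(Br)cc(CC=C(C)C)c(O[Si](C(C)C)(C(C)C)C(C)C)c1CC=C(C)C)C1CCC(OCC=C)=CC1=O | intermediate
15 | ethyl (2R)-2-[4-(allyloxy)-2-oxocyclohex-3-en-1-yl]-3-[2-bromo-4,6-bis(3-methylbut-2-en-1-yl)-5-(triisopropylsilyloxy)phenoxy]-2-hydroxypropanoate (epimers at cyclohexenone C1) | CCOC(=O)[C@](O)(COc1c(Br)cc(CC=C(C)C)c(O[Si](C(C)C)(C(C)C)C(C)C)c1CC=C(C)C)C1CCC(OCC=C)=CC1=O | intermediate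
16 | ethyl (2R)-2-[4-(allyloxy)-2-(triethylsilyloxy)cyclohexa-2,4-dien-1-yl]-3-[2-bromo-4,6-bis(3-methylbut-2-en-1-yl)-5-(triisopropylsilyloxy)phenoxy]-2-(triethylsilyloxy)propanoate (not isolated) | CCOC(=O)[C@](O[Si](CC)(CC)CC)(COc1c(Br)cc(CC=C(C)C)c(O[Si](C(C)C)(C(C)C)C(C)C)c1CC=C(C)C)C1CC=C(OCC=C)C=C1O[Si](CC)(CC)CC | intermediate
17 | ethyl (2R)-2-[4-(allyloxy)-2-(triethylsilyloxy)phenyl]-3-[2-bromo-4,6-bis(3-methylbut-2-en-1-yl)-5-(triisopropylsilyloxy)phenoxy]-2-(triethylsilyloxy)propanoate | CCOC(=O)[C@](O[Si](CC)(CC)CC)(COc1c(Br)cc(CC=C(C)C)c(O[Si](C(C)C)(C(C)C)C(C)C)c1CC=C(C)C)c1ccc(OCC=C)cc1O[Si](CC)(CC)CC | intermediate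
18 | aryllithium from 17, lithium in place of bromine (not isolated) | CCOC(=O)[C@](O[Si](CC)(CC)CC)(COc1c([Li])cc(CC=C(C)C)c(O[Si](C(C)C)(C(C)C)C(C)C)c1CC=C(C)C)c1ccc(OCC=C)cc1O[Si](CC)(CC)CC | intermediate
19 | (3R)-3-[4-(allyloxy)-2-(triethylsilyloxy)phenyl]-6,8-bis(3-methylbut-2-en-1-yl)-3-(triethylsilyloxy)-7-(triisopropylsilyloxy)chroman-4-one | CC(C)=CCc1cc2c(c(CC=C(C)C)c1O[Si](C(C)C)(C(C)C)C(C)C)OC[C@](O[Si](CC)(CC)CC)(c1ccc(OCC=C)cc1O[Si](CC)(CC)CC)C2=O | intermediate
20 | (3R)-3-[4-(allyloxy)-2-hydroxyphenyl]-3,7-dihydroxy-6,8-bis(3-methylbut-2-en-1-yl)chroman-4-one | CC(C)=CCc1cc2c(c(CC=C(C)C)c1O)OC[C@](O)(c1ccc(OCC=C)cc1O)C2=O | intermediate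
21 | (3R)-3-(2,4-dihydroxyphenyl)-3,7-dihydroxy-6,8-bis(3-methylbut-2-en-1-yl)chroman-4-one | CC(C)=CCc1cc2c(c(CC=C(C)C)c1O)OC[C@](O)(c1ccc(O)cc1O)C2=O | target

**Step count and risks**
Total: 12 steps. Longest linear sequence: 10 steps (steps 1–5 and 8–12).

Steps most likely to fail:

1. Step 8. Facial selectivity may erode if the aryl ether oxygen or a one-point complex competes with the ketone–ester chelate on copper, and conversion may be slow at the substituted enol ether carbon.
 - Fallback (auxiliary control): sets out from phenol 7 and returns at chromanone 19.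
 - (1R,2S,5R)-8-Phenylmenthol is acylated with bromopyruvoyl chloride (pyridine, CH2Cl2) to 8-phenylmenthyl bromopyruvate F1.
 - F1 alkylates 7 under the conditions of step 5 to give the 8-phenylmenthyl aryloxypyruvate F2.
 - Diene 13 is added under SnCl4 (CH2Cl2, −78 °C) in a substrate-controlled Mukaiyama aldol. In the chelated keto ester the phenyl ring of the auxiliary is expected to cover the re face, so the si face is attacked as in the catalytic step, and aqueous work-up should give the (2R)-configured 8-phenylmenthyl aldol adduct F3.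
 - Silylation and DDQ dehydrogenation as in step 9 give the bis(triethylsilyl) 8-phenylmenthyl ester F4.
 - The bromine–lithium exchange of step 10 closes ring C with loss of the auxiliary alkoxide and gives 19.

2. Step 9. DDQ may oxidise the benzylic–allylic CH2 of the prenyl groups, or the new aryl silyl ether may be partly lost during dehydrogenation, so that mixtures result.
 - Fallback (selenoxide elimination): sets out from 15 and returns at 17.
 - Dienol ether 16 is generated as before and treated with PhSeCl at −78 °C, which should selenenylate the oxygen-activated terminal carbon C5' to give the γ-phenylselanyl enone F5.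
 - Oxidation with NaIO4 (NaHCO3, aq. THF), selenoxide syn-elimination across C5'–C6' and tautomerisation give the phenol F6.
 - TESCl and imidazole (DMF) convert F6 into 17.

3. Step 10. Acylation of the aryllithium by the hindered, fully substituted ester may be slow, so that proton quench (net loss of bromine) or attack of t-BuLi at the allyl ether competes.
 - Fallback (aldehyde route): sets out from 17 and returns at 19.
 - i-Bu2AlH (CH2Cl2, −78 °C) reduces the ester to the aldehyde F7.
 - Bromine–lithium exchange with t-BuLi (THF, −78 °C) then closes ring C onto the more electrophilic and less hindered aldehyde to give the chroman-4-ol F8 as a mixture of C4 epimers.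
 - Dess–Martin periodinane (NaHCO3, CH2Cl2) oxidises F8 to 19.

**Further compounds**
F1 | step 8 | (1R,2S,5R)-5-methyl-2-(2-phenylpropan-2-yl)cyclohexyl 3-bromo-2-oxopropanoate | CC(C)(c1ccccc1)[C@@H]1CC[C@@H](C)C[C@H]1OC(=O)C(=O)CBr
F2 | step 8 | (1R,2S,5R)-5-methyl-2-(2-phenylpropan-2-yl)cyclohexyl 3-[2-bromo-4,6-bis(3-methylbut-2-en-1-yl)-5-(triisopropylsilyloxy)phenoxy]-2-oxopropanoate | CC(C)(c1ccccc1)[C@@H]1CC[C@@H](C)C[C@H]1OC(=O)C(=O)COc1c(Br)cc(CC=C(C)C)c(O[Si](C(C)C)(C(C)C)C(C)C)c1CC=C(C)C
F3 | step 8 | (1R,2S,5R)-5-methyl-2-(2-phenylpropan-2-yl)cyclohexyl (2R)-2-[4-(allyloxy)-2-oxocyclohex-3-en-1-yl]-3-[2-bromo-4,6-bis(3-methylbut-2-en-1-yl)-5-(triisopropylsilyloxy)phenoxy]-2-hydroxypropanoate | CC(C)(c1ccccc1)[C@@H]1CC[C@@H](C)C[C@H]1OC(=O)[C@](O)(COc1c(Br)cc(CC=C(C)C)c(O[Si](C(C)C)(C(C)C)C(C)C)c1CC=C(C)C)C1CCC(OCC=C)=CC1=O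
F4 | step 8 | (1R,2S,5R)-5-methyl-2-(2-phenylpropan-2-yl)cyclohexyl (2R)-2-[4-(allyloxy)-2-(triethylsilyloxy)phenyl]-3-[2-bromo-4,6-bis(3-methylbut-2-en-1-yl)-5-(triisopropylsilyloxy)phenoxy]-2-(triethylsilyloxy)propanoate | CC(C)(c1ccccc1)[C@@H]1CC[C@@H](C)C[C@H]1OC(=O)[C@](O[Si](CC)(CC)CC)(COc1c(Br)cc(CC=C(C)C)c(O[Si](C(C)C)(C(C)C)C(C)C)c1CC=C(C)C)c1ccc(OCC=C)cc1O[Si](CC)(CC)CC
F5 | step 9 | ethyl (2R)-2-[4-(allyloxy)-2-oxo-5-(phenylselanyl)cyclohex-3-en-1-yl]-3-[2-bromo-4,6-bis(3-methylbut-2-en-1-yl)-5-(triisopropylsilyloxy)phenoxy]-2-(triethylsilyloxy)propanoate | CCOC(=O)[C@](O[Si](CC)(CC)CC)(COc1c(Br)cc(CC=C(C)C)c(O[Si](C(C)C)(C(C)C)C(C)C)c1CC=C(C)C)C1CC([Se]c2ccccc2)C(OCC=C)=CC1=O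
F6 | step 9 | ethyl (2R)-2-[4-(allyloxy)-2-hydroxyphenyl]-3-[2-bromo-4,6-bis(3-methylbut-2-en-1-yl)-5-(triisopropylsilyloxy)phenoxy]-2-(triethylsilyloxy)propanoate | CCOC(=O)[C@](O[Si](CC)(CC)CC)(COc1c(Br)cc(CC=C(C)C)c(O[Si](C(C)C)(C(C)C)C(C)C)c1CC=C(C)C)c1ccc(OCC=C)cc1O
F7 | step 10 | (2R)-2-[4-(allyloxy)-2-(triethylsilyloxy)phenyl]-3-[2-bromo-4,6-bis(3-methylbut-2-en-1-yl)-5-(triisopropylsilyloxy)phenoxy]-2-(triethylsilyloxy)propanal | O=C[C@](O[Si](CC)(CC)CC)(COc1c(Br)cc(CC=C(C)C)c(O[Si](C(C)C)(C(C)C)C(C)C)c1CC=C(C)C)c1ccc(OCC=C)cc1O[Si](CC)(CC)CC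
F8 | step 10 | (3R)-3-[4-(allyloxy)-2-(triethylsilyloxy)phenyl]-6,8-bis(3-methylbut-2-en-1-yl)-3-(triethylsilyloxy)-7-(triisopropylsilyloxy)chroman-4-ol (C4 epimers) | CC(C)=CCc1cc2c(c(CC=C(C)C)c1O[Si](C(C)C)(C(C)C)C(C)C)OC[C@](O[Si](CC)(CC)CC)(c1ccc(OCC=C)cc1O[Si](CC)(CC)CC)C2O
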